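Saturday's flask takes its substrate at a steady rate over 80 min, and we want its contents at 80 min, as dosing ends.

the same everywhere: enzyme 0.02 mol%
- Saturday's: substrate 0.024 M (fed, over 80 min); the very flask that is asked about, followed so far
- Monday's: substrate 0.016 M (fed, over 80 min); run made earlier
- flask: substrate 0.024 M (fed, over 80 min); time 80 min

- Saturday's (time / min: product / %, substrate / %): 2.00: 1.5, 1.3; 6.00: 3.1, 5.0; 12.0: 7.6, 4.7; 15.0: 12.7, 5.4; 25.0: 22.3, 5.9
- Monday's (time / min: product / %, substrate / %): 12.0: 7.7, 7.3; 25.0: 23.2, 8.9; 30.0: 27.7, 11.3; 50.0: 51.8, 11.2; 60.0: 63.7, 9.5

(scatter of a reading: 1 percentage point)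

* concentration of product at 80 min, in M
* concentration of substrate at 80 min, in M

- the analysis behind the earlier runs scatters by 1 percentage point, standard deviation
- percentages count the whole charge, also what has not yet gone in

1. Turnover starts at zero and climbs until it matches the feed rate. From then on, while the feed lasts, the share of the charge standing as substrate, times the dosing time, is how long substrate waits. Saturday's readings from 12.0 min stand near 5.33%, a wait of 4.27 min. Monday's from 25.0 min stand near 10.2%, a wait of 8.18 min.

2. Enzyme follows the charge, so Monday's flask has 0.667 of Saturday's enzyme, and its wait reads longer by a factor 1.92. We take the wait as inverse to enzyme. Scaling Monday's to Saturday's enzyme and averaging gives the lag, the time by which product trails the feed, a pseudo-first-order lifetime: 4.86 min.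

3. Monday's later pair of substrate readings is 1.02 times the earlier pair, so we count no slowing with time.

4. We therefore expect 0.00146 M of substrate at 80 min and 0.0225 M of product. The forecast says 0.0016 M and 0.0223 M, holding that “The steady free substrate should therefore be the same in absolute terms”; its substrate is higher than ours.

5. The flask gives 0.00158 M of substrate and 0.0224 M of product, and the forecast stands.

    substrate + enzyme → product + enzyme, rate k1*[substrate]*[enzyme]/(1 + ([substrate]/Km1) + ([substrate]/Ksi1)^2) (9.10 mM, 13.0 mM, k = 47000 /M/min)

6. In Saturday's flask, substrate went to product with enzyme at 100% of its charge at 40.0 min and 100% at 80.0 min; substrate stood at 6.57% and 6.58% at those times, and product rose from 43.4% to 93.4%. After the feed, that flask reached 0% substrate and 100% product by 160 min. Its substrate at 80.0 min, read as a wait, is 5.27 min. For a neighbour flask with 0.08 mol% of enzyme, our lag scales to 1.22 min, which means 1.52% of the charge as substrate; at 80.0 min that neighbour holds 1.44%.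

The data are simulated with constants of no real substance; the scatter is artificial.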